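(Readings and results come from a simulation on assumed constants; scatter was added.)

- A small charge of starting material, 0.11 M in the amber run, is down to 50.3 % of itself after 25.0 h. We want the flask, with 0.22 M of starting material, gas held at 44 mM and 0.132 M of solid first nucleophile, at 30 h.

all flasks: gas 44 mM (held)

|  | starting material | solid first nucleophile | remark | time |
|---|---|---|---|---|
| amber | 0.11 M | 0.132 M | run made earlier |  |
| green | 0.17 M | 0.132 M | run made earlier |  |
| violet | 0.22 M | 0.20 M | run made earlier |  |
| flask | 0.22 M | 0.132 M |  | 30 h |

- amber (time / h: starting material / %, other capture product / %, target / %): 3.00: 91.1, 5.5, 0.2; 8.00: 79.2, 18.3, 0.4; 15.0: 67.0, 31.0, 0.1; 25.0: 50.3, 47.4, 0.2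
- green (time / h: starting material / %, other capture product / %, target / %): 2.00: 95.0, 3.3, 0; 4.00: 90.5, 7.8, 0; 10.0: 76.1, 21.8, 0.7; 25.0: 51.1, 48.8, 0
- violet (time / h: starting material / %, other capture product / %, target / %): 3.00: 92.6, 6.2, 0; 8.00: 80.8, 17.2, 0.5; 15.0: 67.0, 32.0, 0; 25.0: 50.6, 48.1, 1.3

(standard deviation of a reading: 0.5 percentage points)

- at the start none of the gas is in solution
- at the start none of the solid first nucleophile is in solution

- starting material present at 30 h, in percent of the starting material charged
- other capture product present at 30 h, in percent of the starting material charged

- The odd thing is the violet run. Its charge is twice the amber one, yet it stands at 50.6 % after 25.0 h. So violet lost 0.109 M where amber lost 0.0547 M in the same hours, and with 0.20 M of solid instead of 0.132 M.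
- This clears up when we count shares instead of amounts. We read the runs as losing a fixed share per hour (first order), so the clock is the half-life t½, the time in which the starting material halves.
- The amber, green and violet readings at 25.0 h average 50.7 %, which gives t½ = 25.5 h.
- Our flask has the violet charge of starting material and the amber charge of solid, and it runs for N = t/t½ = 1.18 half-lives, so we expect 44.2 % starting material.
- At 25.0 h the readings of the runs leave on average a gap of 1.2 percentage points between the charge and the sum of starting material and other capture product. Keeping that gap, we expect 54.6 % other capture product in our flask.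
- The forecast gives 45 % and 53.3 %, not our figures: “The rate then sags slightly, so I shade starting material up and product down.”
- The flask gives 44.0 % starting material and 54.7 % other capture product.

    starting material → intermediate (k = 7.60 × 10⁻⁶ s⁻¹)
    first nucleophile + intermediate ⇌ target (K = 2.00 L mol⁻¹, k = 0.00250 L mol⁻¹ s⁻¹)
    second nucleophile + intermediate → other capture product (k = 0.00710 L mol⁻¹ s⁻¹)
    gas ⇌ second nucleophile, rate k4*(csat - [second nucleophile]) (kL = 0.00140 s⁻¹)
    solid first nucleophile ⇌ first nucleophile, rate k5*(cs5 - [first nucleophile]) while solid is left; crystals form when [first nucleophile] > cs5 (solubility = 0.220 M, k = 5.40 × 10⁻⁶ s⁻¹)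

- What is neither of these in the flask at 30.0 h is 1.11 % intermediate and 0.216 % target.
- Read at 5.0 d, the same flask has run 4.71 half-lives, so our count leaves 3.82 % starting material, and that flask stands at 3.75 %.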